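**Retrosynthetic overview**
- Moracin Q ⇐ hydrogenolysis of its tri-O-benzyl ether ⇐ Krapcho demethoxycarbonylation of an α-aryl β-keto ester.
- Key disconnection: the side-chain CH–C(=O) bond, made by an intermolecular crossed Claisen condensation of the lithium enolate of a methyl (benzofuran-4-yl)acetate with isobutyryl chloride.
- Furan ring (the only ring formed; both benzene rings are bought) ⇐ Sonogashira coupling and 5-endo-dig cyclisation of an o-iodophenol with 3,5-bis(benzyloxy)phenylacetylene.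
- o-Iodophenol arylacetate ⇐ aromatic Claisen rearrangement of an allyl ether (places the C-4 carbon), O-methylation, Lemieux–Johnson and Pinnick oxidations, esterification with MOM loss, iodination.
- Differentiated trioxygenated benzene ⇐ 2,4-dihydroxybenzaldehyde (4-O-MOM, 2-O-benzyl, Baeyer–Villiger); alkyne ⇐ 3,5-dihydroxybenzaldehyde (benzylation, Ohira–Bestmann).

Assumption: moracin Q as drawn has no stereogenic element, so it is made as the achiral compound; the racemic stereocentres of two transient intermediates are destroyed again.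

**Route**

Step 1
Reactants: 1 3,5-dihydroxybenzaldehyde
Product: 2 3,5-bis(benzyloxy)benzaldehyde
Conditions: BnBr (2.3 equiv), K2CO3, DMF, 60 °C
Reagents that add atoms: benzyl bromide, BrCc1ccccc1
Why: Williamson ether synthesis on both phenoxides installs benzyl ethers that are removed together in the last step.

Step 2
Reactants: 2 3,5-bis(benzyloxy)benzaldehyde
Product: 3 1,3-bis(benzyloxy)-5-ethynylbenzene
Conditions: dimethyl (1-diazo-2-oxopropyl)phosphonate, K2CO3, MeOH–THF, 0 °C → rt
Reagents that add atoms: dimethyl (1-diazo-2-oxopropyl)phosphonate, CC(=O)C(=[N+]=[N-])P(=O)(OC)OC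
Why: Ohira–Bestmann (Seyferth–Gilbert) homologation turns the non-enolisable aryl aldehyde into the terminal alkyne under mild base.

Step 3
Reactants: 4 2,4-dihydroxybenzaldehyde
Product: 5 2-hydroxy-4-(methoxymethoxy)benzaldehyde
Conditions: MOMCl (1.1 equiv), K2CO3, acetone, 0 °C → rt
Reagents that add atoms: chloromethyl methyl ether, COCCl
Why: Regioselective Williamson-type O-alkylation, because the 4-OH para to the aldehyde is the more acidic phenol while the 2-OH is held in a hydrogen bond to the carbonyl.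

Step 4
Reactants: 5 2-hydroxy-4-(methoxymethoxy)benzaldehyde
Product: 6 2-(benzyloxy)-4-(methoxymethoxy)benzaldehyde
Conditions: BnBr, K2CO3, DMF, 60 °C
Reagents that add atoms: benzyl bromide, BrCc1ccccc1
Why: Williamson ether synthesis on the remaining phenol gives the benzyl ether that will become the 6-OH of the target.

Step 5
Reactants: 6 2-(benzyloxy)-4-(methoxymethoxy)benzaldehyde
Product: 8 2-(benzyloxy)-4-(methoxymethoxy)phenol, via aryl formate 7 (not isolated)
Conditions: mCPBA, CH2Cl2, 0 °C → rt; aq. NaHCO3 wash; then K2CO3 (cat.), MeOH, rt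
Reagents that add atoms: meta-chloroperoxybenzoic acid, OOC(=O)c1cccc(Cl)c1
Why: Baeyer–Villiger (Dakin-type) oxidation, in which the electron-rich aryl group migrates to oxygen and the resulting formate is cleaved by methanolysis.

Step 6
Reactants: 8 2-(benzyloxy)-4-(methoxymethoxy)phenol
Product: 9 1-(allyloxy)-2-(benzyloxy)-4-(methoxymethoxy)benzene
Conditions: allyl bromide, K2CO3, acetone, reflux
Reagents that add atoms: allyl bromide, C=CCBr
Why: Williamson ether synthesis gives the allyl aryl ether needed for the sigmatropic shift.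

Step 7
Reactants: 9 1-(allyloxy)-2-(benzyloxy)-4-(methoxymethoxy)benzene
Product: 10 2-allyl-6-(benzyloxy)-4-(methoxymethoxy)phenol
Conditions: N,N-diethylaniline, 190 °C, argon
Reagents that add atoms: none
Why: Aromatic Claisen rearrangement ([3,3]-sigmatropic) delivers the allyl group to the only free ortho position, which fixes the carbon substituent next to the future methoxy group without a regiochemical choice.

Step 8
Reactants: 10 2-allyl-6-(benzyloxy)-4-(methoxymethoxy)phenol
Product: 11 1-allyl-3-(benzyloxy)-2-methoxy-5-(methoxymethoxy)benzene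
Conditions: MeI, K2CO3, DMF, 40 °C
Reagents that add atoms: iodomethane, CI
Why: Williamson O-methylation of the only free phenol installs the methyl ether of the target.

Step 9
Reactants: 11 1-allyl-3-(benzyloxy)-2-methoxy-5-(methoxymethoxy)benzene
Product: 13 2-[3-(benzyloxy)-2-methoxy-5-(methoxymethoxy)phenyl]acetaldehyde, via vicinal diol 12 (not isolated)
Conditions: OsO4 (2 mol%), NaIO4 (4 equiv), 2,6-lutidine, dioxane–H2O (3:1), rt
Reagents that add atoms: osmium tetroxide, O=[Os](=O)(=O)=O; sodium periodate, [Na+].[O-]I(=O)(=O)=O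
Why: Lemieux–Johnson oxidation, in which catalytic dihydroxylation of the terminal alkene and periodate cleavage of the racemic diol give the arylacetaldehyde while the aryl ethers are untouched.

Step 10
Reactants: 13 2-[3-(benzyloxy)-2-methoxy-5-(methoxymethoxy)phenyl]acetaldehyde
Product: 14 2-[3-(benzyloxy)-2-methoxy-5-(methoxymethoxy)phenyl]acetic acid
Conditions: NaClO2, NaH2PO4, 2-methyl-2-butene, t-BuOH–H2O, 0 °C → rt (crude aldehyde used at once)
Reagents that add atoms: sodium chlorite, [Na+].[O-]Cl=O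
Why: Pinnick oxidation converts the aldehyde to the acid under buffered conditions, and the alkene scavenger protects the electron-rich ring from chlorination.

Step 11
Reactants: 14 2-[3-(benzyloxy)-2-methoxy-5-(methoxymethoxy)phenyl]acetic acid
Product: 15 methyl 2-[3-(benzyloxy)-5-hydroxy-2-methoxyphenyl]acetate
Conditions: HCl (1.25 M in MeOH), 40 °C
Reagents that add atoms: methanol, CO
Why: Fischer esterification and acid-catalysed acetal exchange of the phenolic MOM ether occur in one operation and leave the benzyl ether intact.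

Step 12
Reactants: 15 methyl 2-[3-(benzyloxy)-5-hydroxy-2-methoxyphenyl]acetate
Product: 16 methyl 2-[3-(benzyloxy)-5-hydroxy-6-iodo-2-methoxyphenyl]acetate
Conditions: N-iodosuccinimide (1.05 equiv), MeCN, −10 → 0 °C, dark
Reagents that add atoms: N-iodosuccinimide, O=C1CCC(=O)N1I
Why: Electrophilic aromatic iodination goes to the position ortho to the free hydroxyl and para to the benzyloxy group, which is favoured over the other ortho position lying between two oxygens.

Step 13
Reactants: 16 methyl 2-[3-(benzyloxy)-5-hydroxy-6-iodo-2-methoxyphenyl]acetate; 3 1,3-bis(benzyloxy)-5-ethynylbenzene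
Product: 18 methyl 2-{6-(benzyloxy)-2-[3,5-bis(benzyloxy)phenyl]-5-methoxy-1-benzofuran-4-yl}acetate, via o-alkynylphenol 17 (not isolated)
Conditions: PdCl2(PPh3)2 (5 mol%), CuI (10 mol%), Et3N, DMF, rt → 70 °C
Reagents that add atoms: none
Why: Sonogashira coupling followed by 5-endo-dig cyclisation of the o-alkynylphenol (heteroannulation) forms the furan ring with the aryl group at C-2.

Step 14
Reactants: 18 methyl 2-{6-(benzyloxy)-2-[3,5-bis(benzyloxy)phenyl]-5-methoxy-1-benzofuran-4-yl}acetate; 19 isobutyryl chloride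
Product: 21 methyl 2-{6-(benzyloxy)-2-[3,5-bis(benzyloxy)phenyl]-5-methoxy-1-benzofuran-4-yl}-4-methyl-3-oxopentanoate (racemic), via lithium ester enolate 20 (not isolated)
Conditions: LiN(SiMe3)2 (2.2 equiv), THF, −78 °C; then 19, −78 → 0 °C
Reagents that add atoms: none
Why: Crossed Claisen condensation, in which the preformed arylacetate enolate is C-acylated by the acid chloride and the second equivalent of base deprotonates the β-keto ester as it forms, so over-acylation is blocked; the new α-stereocentre is racemic and is erased in step 15.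

Step 15
Reactants: 21 methyl 2-{6-(benzyloxy)-2-[3,5-bis(benzyloxy)phenyl]-5-methoxy-1-benzofuran-4-yl}-4-methyl-3-oxopentanoate
Product: 22 1-{6-(benzyloxy)-2-[3,5-bis(benzyloxy)phenyl]-5-methoxy-1-benzofuran-4-yl}-3-methylbutan-2-one
Conditions: LiCl, DMSO–H2O, 140 °C
Reagents that add atoms: none
Why: Krapcho demethoxycarbonylation (chloride demethylation, loss of CO2, protonation) removes the ester under neutral conditions that spare the benzyl ethers and the benzofuran.

Step 16
Reactants: 22 1-{6-(benzyloxy)-2-[3,5-bis(benzyloxy)phenyl]-5-methoxy-1-benzofuran-4-yl}-3-methylbutan-2-one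
Product: 23 moracin Q
Conditions: H2 (1 atm), 10% Pd/C, EtOAc–MeOH, rt
Reagents that add atoms: none
Why: Catalytic hydrogenolysis cleaves the three benzyl aryl ethers while the methyl ether, the dialkyl ketone and the aromatic benzofuran are inert at 1 atm and room temperature, giving the achiral target.

**Compound list**

1 | 3,5-dihydroxybenzaldehyde | O=Cc1cc(O)cc(O)c1 | starting material
2 | 3,5-bis(benzyloxy)benzaldehyde | O=Cc1cc(OCc2ccccc2)cc(OCc2ccccc2)c1 | intermediate
3 | 1,3-bis(benzyloxy)-5-ethynylbenzene | C#Cc1cc(OCc2ccccc2)cc(OCc2ccccc2)c1 | intermediate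
4 | 2,4-dihydroxybenzaldehyde | O=Cc1ccc(O)cc1O | starting material
5 | 2-hydroxy-4-(methoxymethoxy)benzaldehyde | O=Cc1ccc(OCOC)cc1O | intermediate
6 | 2-(benzyloxy)-4-(methoxymethoxy)benzaldehyde | O=Cc1ccc(OCOC)cc1OCc1ccccc1 | intermediate
7 | 2-(benzyloxy)-4-(methoxymethoxy)phenyl formate (aryl formate, not isolated) | O=COc1ccc(OCOC)cc1OCc1ccccc1 | intermediate
8 | 2-(benzyloxy)-4-(methoxymethoxy)phenol | Oc1ccc(OCOC)cc1OCc1ccccc1 | intermediate
9 | 1-(allyloxy)-2-(benzyloxy)-4-(methoxymethoxy)benzene | C=CCOc1ccc(OCOC)cc1OCc1ccccc1 | intermediate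
10 | 2-allyl-6-(benzyloxy)-4-(methoxymethoxy)phenol | C=CCc1cc(OCOC)cc(OCc2ccccc2)c1O | intermediate
11 | 1-allyl-3-(benzyloxy)-2-methoxy-5-(methoxymethoxy)benzene | C=CCc1cc(OCOC)cc(OCc2ccccc2)c1OC | intermediate
12 | 3-[3-(benzyloxy)-2-methoxy-5-(methoxymethoxy)phenyl]propane-1,2-diol (vicinal diol, racemic, not isolated) | OCC(O)Cc1cc(OCOC)cc(OCc2ccccc2)c1OC | intermediate
13 | 2-[3-(benzyloxy)-2-methoxy-5-(methoxymethoxy)phenyl]acetaldehyde | O=CCc1cc(OCOC)cc(OCc2ccccc2)c1OC | intermediate
14 | 2-[3-(benzyloxy)-2-methoxy-5-(methoxymethoxy)phenyl]acetic acid | OC(=O)Cc1cc(OCOC)cc(OCc2ccccc2)c1OC | intermediate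
15 | methyl 2-[3-(benzyloxy)-5-hydroxy-2-methoxyphenyl]acetate | COC(=O)Cc1cc(O)cc(OCc2ccccc2)c1OC | intermediate
16 | methyl 2-[3-(benzyloxy)-5-hydroxy-6-iodo-2-methoxyphenyl]acetate | COC(=O)Cc1c(I)c(O)cc(OCc2ccccc2)c1OC | intermediate
17 | methyl 2-[3-(benzyloxy)-6-{[3,5-bis(benzyloxy)phenyl]ethynyl}-5-hydroxy-2-methoxyphenyl]acetate (o-alkynylphenol, not isolated) | COC(=O)Cc1c(C#Cc2cc(OCc3ccccc3)cc(OCc3ccccc3)c2)c(O)cc(OCc2ccccc2)c1OC | intermediate
18 | methyl 2-{6-(benzyloxy)-2-[3,5-bis(benzyloxy)phenyl]-5-methoxy-1-benzofuran-4-yl}acetate | COC(=O)Cc1c(OC)c(OCc2ccccc2)cc2oc(-c3cc(OCc4ccccc4)cc(OCc4ccccc4)c3)cc12 | intermediate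
19 | isobutyryl chloride (2-methylpropanoyl chloride) | CC(C)C(Cl)=O | starting material
20 | lithium enolate of 18, lithium 2-{6-(benzyloxy)-2-[3,5-bis(benzyloxy)phenyl]-5-methoxy-1-benzofuran-4-yl}-1-methoxyethen-1-olate (not isolated) | [Li+].[O-]C(OC)=Cc1c(OC)c(OCc2ccccc2)cc2oc(-c3cc(OCc4ccccc4)cc(OCc4ccccc4)c3)cc12 | intermediate
21 | methyl 2-{6-(benzyloxy)-2-[3,5-bis(benzyloxy)phenyl]-5-methoxy-1-benzofuran-4-yl}-4-methyl-3-oxopentanoate (racemic) | COC(=O)C(C(=O)C(C)C)c1c(OC)c(OCc2ccccc2)cc2oc(-c3cc(OCc4ccccc4)cc(OCc4ccccc4)c3)cc12 | intermediate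
22 | 1-{6-(benzyloxy)-2-[3,5-bis(benzyloxy)phenyl]-5-methoxy-1-benzofuran-4-yl}-3-methylbutan-2-one | CC(C)C(=O)Cc1c(OC)c(OCc2ccccc2)cc2oc(-c3cc(OCc4ccccc4)cc(OCc4ccccc4)c3)cc12 | intermediate
23 | moracin Q, 1-[2-(3,5-dihydroxyphenyl)-6-hydroxy-5-methoxy-1-benzofuran-4-yl]-3-methylbutan-2-one (achiral) | COc1c(O)cc2oc(-c3cc(O)cc(O)c3)cc2c1CC(=O)C(C)C | target

**Step count**

Total: 16 steps. Longest linear sequence: 14 steps (steps 3–16, from 4 to 23). The two-step alkyne branch (steps 1–2) joins at step 13.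

**Steps most likely to fail, with fallbacks**

Step 12 (site of iodination). If iodination of 15 gives much of the isomer between the hydroxyl and the benzyloxy group, the directing phenol is exchanged. The fallback sets out from acid 14.
- MeI and K2CO3 in DMF give methyl 2-[3-(benzyloxy)-2-methoxy-5-(methoxymethoxy)phenyl]acetate F1.
- Hydrogenolysis (H2, 10% Pd/C, EtOAc) frees the other phenol, giving methyl 2-[3-hydroxy-2-methoxy-5-(methoxymethoxy)phenyl]acetate F2.
- N-Iodosuccinimide in MeCN now iodinates para to the free hydroxyl, giving methyl 2-[3-hydroxy-6-iodo-2-methoxy-5-(methoxymethoxy)phenyl]acetate F3.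
- BnBr and K2CO3 give methyl 2-[3-(benzyloxy)-6-iodo-2-methoxy-5-(methoxymethoxy)phenyl]acetate F4.
- HCl in MeOH removes the MOM group, and the route is rejoined at 16.

Step 13 (coupling and ring closure on a hindered free iodophenol). If the one-pot heteroannulation stalls, coupling and ring closure are separated. The fallback sets out from 16.
- Ac2O and pyridine give methyl 2-[5-acetoxy-3-(benzyloxy)-6-iodo-2-methoxyphenyl]acetate F5.
- Sonogashira coupling with 3 (PdCl2(PPh3)2, CuI, Et3N, THF, rt) gives methyl 2-[5-acetoxy-3-(benzyloxy)-6-{[3,5-bis(benzyloxy)phenyl]ethynyl}-2-methoxyphenyl]acetate F6.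
- K2CO3 in MeOH removes the acetate, and the route is rejoined at 17, here isolated.
- 17 is closed to 18 by base-mediated 5-endo-dig cyclisation (Cs2CO3, DMF, 60 °C) instead of by the metal catalysts.

Step 14 (O- versus C-acylation of a hindered, stabilised enolate). If acylation with the acid chloride gives enol ester or poor conversion, the same bond is made by an aldol addition followed by oxidation. The fallback sets out from 18.
- The enolate 20, made with 1.1 equiv LiN(SiMe3)2, is treated with isobutyraldehyde at −78 °C and quenched cold, giving methyl 2-{6-(benzyloxy)-2-[3,5-bis(benzyloxy)phenyl]-5-methoxy-1-benzofuran-4-yl}-3-hydroxy-4-methylpentanoate F7 as a mixture of racemic diastereomers.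
- Dess–Martin periodinane in CH2Cl2 oxidises the alcohol, and the route is rejoined at 21.

**Further compounds**

F1 | step 12 | methyl 2-[3-(benzyloxy)-2-methoxy-5-(methoxymethoxy)phenyl]acetate | COC(=O)Cc1cc(OCOC)cc(OCc2ccccc2)c1OC
F2 | step 12 | methyl 2-[3-hydroxy-2-methoxy-5-(methoxymethoxy)phenyl]acetate | COC(=O)Cc1cc(OCOC)cc(O)c1OC
F3 | step 12 | methyl 2-[3-hydroxy-6-iodo-2-methoxy-5-(methoxymethoxy)phenyl]acetate | COC(=O)Cc1c(I)c(OCOC)cc(O)c1OC
F4 | step 12 | methyl 2-[3-(benzyloxy)-6-iodo-2-methoxy-5-(methoxymethoxy)phenyl]acetate | COC(=O)Cc1c(I)c(OCOC)cc(OCc2ccccc2)c1OC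
F5 | step 13 | methyl 2-[5-acetoxy-3-(benzyloxy)-6-iodo-2-methoxyphenyl]acetate | COC(=O)Cc1c(I)c(OC(C)=O)cc(OCc2ccccc2)c1OC
F6 | step 13 | methyl 2-[5-acetoxy-3-(benzyloxy)-6-{[3,5-bis(benzyloxy)phenyl]ethynyl}-2-methoxyphenyl]acetate | COC(=O)Cc1c(C#Cc2cc(OCc3ccccc3)cc(OCc3ccccc3)c2)c(OC(C)=O)cc(OCc2ccccc2)c1OC
F7 | step 14 | methyl 2-{6-(benzyloxy)-2-[3,5-bis(benzyloxy)phenyl]-5-methoxy-1-benzofuran-4-yl}-3-hydroxy-4-methylpentanoate (diastereomer mixture, racemic) | COC(=O)C(C(O)C(C)C)c1c(OC)c(OCc2ccccc2)cc2oc(-c3cc(OCc4ccccc4)cc(OCc4ccccc4)c3)cc12
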